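**Plan**

- Retrosynthetic cuts: C6 silyl ether; ring D at C13–C16 (vinyl radical) and C15–C16 (alkynyl addition to a C15 aldehyde); ring C at C8–C14 and C9–C11 (butadiene Diels–Alder); lactone at C8=C9 and C7–O20 (Knoevenagel after acylation of O20); C1–O (iodolactone from the C6 acid); ring A at C5–C10.
- Enabling feature: ring A holds C5 (bearing C6) beside the spiro quaternary C10 and next to quaternary C4. With C6 as the carbonyl of a δ-lactone closed on O–C2, and a C1=C10 alkene on C2, the lactone silyl ketene acetal can join C5 to C10 by a [3,3] shift. The lactone contracts to ring A and leaves C6 as CO2H and C1=C2 as handles.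
- Forward order: acyclic C4 quaternary centre → 6-alkenyl δ-lactone 22 → ring A → C1–O and C6 alcohol → spiro δ-lactone → ring C → ring D.
- Stereochemistry: C4 by Eschenmoser–Claisen chirality transfer from (S)-but-3-yn-2-ol; lactone carbinol C2 by Ru transfer hydrogenation; alkene geometry by directed trans-hydroalumination; C5 and C10 by the boat Claisen; C1 by the lactone bridge; C8 and C9 by Diels–Alder addition anti to C5; C13 by ring constraint.

Key step: step 15

Remark: atom numbers are those of the ent-kaurane skeleton of the target (C1–C5 and C10 = ring A, C6 on C5, C7 = lactone carbonyl, C19 on C4, C20 on C10). The C15 carbinol made in step 29 is carried as both epimers because step 31 removes that centre.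

**Route**

Step 1
Reactants: 1 (S)-but-3-yn-2-ol; 2 oxirane
Product: 3 (5S)-hex-3-yne-1,5-diol
Conditions: n-BuLi (2.2 equiv), THF/DMPU, −78 °C; then 2, −78 → 0 °C; H2O
Reagents that add atoms: none
Why: The C,O-dilithiated propargylic alcohol opens the epoxide at the acetylide carbon only (acetylide alkylation), and the carbinol centre is not touched.

Step 2
Reactants: 3 (5S)-hex-3-yne-1,5-diol
Product: 4 (2S)-6-[(triethylsilyl)oxy]hex-3-yn-2-ol
Conditions: Et3SiCl (1.05 equiv), imidazole, CH2Cl2, −78 → 0 °C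
Reagents that add atoms: chlorotriethylsilane, CC[Si](Cl)(CC)CC
Why: Silyl ether formation is much faster at the primary hydroxyl than at the secondary propargylic one (steric differentiation).

Step 3
Reactants: 4 (2S)-6-[(triethylsilyl)oxy]hex-3-yn-2-ol
Product: 5 (2S,3Z)-4-iodo-6-[(triethylsilyl)oxy]hex-3-en-2-ol
Conditions: NaAlH2(OCH2CH2OMe)2, THF, 0 °C → rt; then I2, −78 °C
Reagents that add atoms: iodine, II
Why: Hydroxyl-directed trans-hydroalumination of the propargylic alcohol puts hydride on the proximal and aluminium on the distal alkyne carbon, and iodinolysis with retention gives the (Z)-iodoalkene.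

Step 4
Reactants: 5 (2S,3Z)-4-iodo-6-[(triethylsilyl)oxy]hex-3-en-2-ol
Product: 6 (2S,3E)-4-methyl-6-[(triethylsilyl)oxy]hex-3-en-2-ol
Conditions: Me2CuLi (3 equiv), Et2O, 0 °C
Reagents that add atoms: lithium dimethylcuprate, [Li+].C[Cu-]C
Why: Cuprate substitution of the alkenyl iodide (Corey–Posner coupling) keeps the alkene geometry, so the new methyl group ends cis to the carbinol carbon.

Step 5
Reactants: 6 (2S,3E)-4-methyl-6-[(triethylsilyl)oxy]hex-3-en-2-ol; 7 1,1-dimethoxy-N,N-dimethylethanamine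
Product: 9 (3S,4E)-N,N,3-trimethyl-3-{2-[(triethylsilyl)oxy]ethyl}hex-4-enamide, via ketene N,O-acetal 8 (not isolated)
Conditions: 7 (5 equiv), xylene, 140 °C, MeOH distilled off
Reagents that add atoms: none
Why: Eschenmoser–Claisen rearrangement through a chair with the carbinol methyl equatorial transfers the (S) carbinol configuration suprafacially across the (E)-alkene to the new quaternary carbon C4 and leaves an (E)-propenyl group.

Step 6
Reactants: 9 (3S,4E)-N,N,3-trimethyl-3-{2-[(triethylsilyl)oxy]ethyl}hex-4-enamide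
Product: 11 (3S)-4-hydroxy-N,N,3-trimethyl-3-{2-[(triethylsilyl)oxy]ethyl}butanamide, via aldehyde 10 (not isolated)
Conditions: O3, CH2Cl2/MeOH, −78 °C; then NaBH4, −78 → 0 °C
Reagents that add atoms: ozone, [O-][O+]=O
Why: Ozonolysis with reductive work-up cuts the propenyl group down to the C19 hydroxymethyl group, and the tertiary amide does not lactonise under these basic conditions.

Step 7
Reactants: 11 (3S)-4-hydroxy-N,N,3-trimethyl-3-{2-[(triethylsilyl)oxy]ethyl}butanamide
Product: 12 (3S)-4-[(4-methoxybenzyl)oxy]-N,N,3-trimethyl-3-{2-[(triethylsilyl)oxy]ethyl}butanamide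
Conditions: NaH, 4-methoxybenzyl chloride, Bu4NI (cat.), THF/DMF, 0 °C → rt
Reagents that add atoms: 4-methoxybenzyl chloride, COc1ccc(CCl)cc1
Why: Williamson etherification of the neopentyl alkoxide with a benzylic chloride activated by iodide should protect C19 OH before any acid-level carbon is unveiled.

Step 8
Reactants: 12 (3S)-4-[(4-methoxybenzyl)oxy]-N,N,3-trimethyl-3-{2-[(triethylsilyl)oxy]ethyl}butanamide; 13 benzyl prop-2-yn-1-yl ether
Product: 14 (6S)-1-(benzyloxy)-7-[(4-methoxybenzyl)oxy]-6-methyl-6-{2-[(triethylsilyl)oxy]ethyl}hept-2-yn-4-one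
Conditions: 13, n-BuLi, THF, −78 °C; BF3·OEt2; then 12, −78 °C; aq. NH4Cl
Reagents that add atoms: none
Why: A lithium acetylide activated by BF3 adds once to an N,N-dimethylamide and the tetrahedral adduct collapses only on work-up, which gives the ynone (alkynylation of a tertiary amide).

Step 9
Reactants: 14 (6S)-1-(benzyloxy)-7-[(4-methoxybenzyl)oxy]-6-methyl-6-{2-[(triethylsilyl)oxy]ethyl}hept-2-yn-4-one
Product: 15 (4S,6S)-1-(benzyloxy)-7-[(4-methoxybenzyl)oxy]-6-methyl-6-{2-[(triethylsilyl)oxy]ethyl}hept-2-yn-4-ol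
Conditions: RuCl[(S,S)-TsDPEN](p-cymene) (2 mol %), i-PrOH, rt
Reagents that add atoms: none
Why: Noyori asymmetric transfer hydrogenation of an alkynyl ketone, in which the catalyst distinguishes alkynyl from alkyl, should set the (S) carbinol C2 regardless of the remote quaternary centre.

Step 10
Reactants: 15 (4S,6S)-1-(benzyloxy)-7-[(4-methoxybenzyl)oxy]-6-methyl-6-{2-[(triethylsilyl)oxy]ethyl}hept-2-yn-4-ol
Product: 16 (2Z,4S,6S)-1-(benzyloxy)-2-iodo-7-[(4-methoxybenzyl)oxy]-6-methyl-6-{2-[(triethylsilyl)oxy]ethyl}hept-2-en-4-ol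
Conditions: NaAlH2(OCH2CH2OMe)2, THF, 0 °C; then I2, −78 °C
Reagents that add atoms: iodine, II
Why: Alkoxide-directed trans-hydroalumination followed by iodination puts iodine on C10 cis to the carbinol carbon C2 and leaves CH2OBn (C20) trans to it.

Step 11
Reactants: 16 (2Z,4S,6S)-1-(benzyloxy)-2-iodo-7-[(4-methoxybenzyl)oxy]-6-methyl-6-{2-[(triethylsilyl)oxy]ethyl}hept-2-en-4-ol; 17 (tributylstannyl)methanol
Product: 18 (2E,4S,6S)-2-[(benzyloxy)methyl]-7-[(4-methoxybenzyl)oxy]-6-methyl-6-{2-[(triethylsilyl)oxy]ethyl}hept-2-ene-1,4-diol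
Conditions: Pd(PPh3)4 (5 mol %), 1,4-dioxane, 90 °C
Reagents that add atoms: none
Why: Stille coupling of the alkenyl iodide with the hydroxymethylstannane keeps the alkene geometry, so the new CH2OH (C9) is cis to C2 and CH2OBn (C20) trans.

Step 12
Reactants: 18 (2E,4S,6S)-2-[(benzyloxy)methyl]-7-[(4-methoxybenzyl)oxy]-6-methyl-6-{2-[(triethylsilyl)oxy]ethyl}hept-2-ene-1,4-diol
Product: 19 (2Z,4S,6S)-1-(benzyloxy)-2-({[tert-butyl(dimethyl)silyl]oxy}methyl)-7-[(4-methoxybenzyl)oxy]-6-methyl-6-{2-[(triethylsilyl)oxy]ethyl}hept-2-en-4-ol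
Conditions: t-BuMe2SiCl (1.05 equiv), imidazole, CH2Cl2, 0 °C
Reagents that add atoms: tert-butylchlorodimethylsilane, CC(C)(C)[Si](C)(C)Cl
Why: Silylation is faster at the primary allylic hydroxyl (C9) than at the secondary one (C2).

Step 13
Reactants: 19 (2Z,4S,6S)-1-(benzyloxy)-2-({[tert-butyl(dimethyl)silyl]oxy}methyl)-7-[(4-methoxybenzyl)oxy]-6-methyl-6-{2-[(triethylsilyl)oxy]ethyl}hept-2-en-4-ol
Product: 20 (3S,5S,6Z)-8-(benzyloxy)-7-({[tert-butyl(dimethyl)silyl]oxy}methyl)-3-{[(4-methoxybenzyl)oxy]methyl}-3-methyloct-6-ene-1,5-diol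
Conditions: pyridinium 4-toluenesulfonate (cat.), MeOH, 0 °C
Reagents that add atoms: none
Why: Mild acid methanolysis removes the primary triethylsilyl ether much faster than the tert-butyldimethylsilyl ether (selective desilylation).

Step 14
Reactants: 20 (3S,5S,6Z)-8-(benzyloxy)-7-({[tert-butyl(dimethyl)silyl]oxy}methyl)-3-{[(4-methoxybenzyl)oxy]methyl}-3-methyloct-6-ene-1,5-diol
Product: 22 (4R,6S)-6-[(1Z)-3-(benzyloxy)-2-({[tert-butyl(dimethyl)silyl]oxy}methyl)prop-1-en-1-yl]-4-{[(4-methoxybenzyl)oxy]methyl}-4-methyloxan-2-one, via lactol 21 (not isolated)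
Conditions: TEMPO (0.2 equiv), PhI(OAc)2 (2.5 equiv), CH2Cl2, rt
Reagents that add atoms: none
Why: The oxoammonium oxidant takes the primary C6 alcohol before the secondary allylic one, the hydroxy aldehyde closes to the lactol and this is oxidised on to the δ-lactone (oxidative lactonisation of a 1,5-diol).

Step 15
Reactants: 22 (4R,6S)-6-[(1Z)-3-(benzyloxy)-2-({[tert-butyl(dimethyl)silyl]oxy}methyl)prop-1-en-1-yl]-4-{[(4-methoxybenzyl)oxy]methyl}-4-methyloxan-2-one
Product: 25 (1R,2R,6R)-2-[(benzyloxy)methyl]-2-({[tert-butyl(dimethyl)silyl]oxy}methyl)-6-{[(4-methoxybenzyl)oxy]methyl}-6-methylcyclohex-3-ene-1-carboxylic acid, via silyl ketene acetal 23 (not isolated), via trimethylsilyl ester 24 (not isolated)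
Conditions: Me3SiCl/Et3N (premixed), KN(SiMe3)2, THF, −78 °C → rt; then toluene, 100 °C; aq. citric acid work-up
Reagents that add atoms: none
Why: Deprotonation at C5 with O-silylation in situ gives the endocyclic silyl ketene acetal 23, whose [3,3] shift (Ireland–Claisen rearrangement of a lactone enolate, known for ω-alkenyl lactones as a ring contraction) breaks O–C2 and joins C5 to C10. Ring A (C5–C10–C1–C2–C3–C4) closes by contraction of the six-membered lactone, whose tether forces a boat transition state shaped like a bicyclo[2.2.2]octane. C5 is set by suprafacial attack on the lactone face that carries the pseudoaxial alkenyl group, which is trans to CH2OPMB, so C6 ends cis to C19. C10 is set by the alkene geometry: CH2OBn (C20), trans to C2 in 22, ends cis to C6 and CH2OTBS (C9) trans to it. The step needs clean C5 enolisation and a boat in which the small C4 methyl, not CH2OPMB, lies under the allyl bridge; the fully substituted C4 (no β-leaving group, only one acidic site) and the cis methyl/alkenyl relationship of 22 secure both. Aqueous acid then hydrolyses silyl ester 24 to acid 25.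

Step 16
Reactants: 25 ring A acid
Product: 26 iodolactone (C6 carboxyl bridged through oxygen to C1 on the C6/C20 face; iodine on C2 trans to that oxygen)
Conditions: I2 (3 equiv), NaHCO3, MeCN/H2O, 0 °C, dark
Reagents that add atoms: iodine, II
Why: In the iodolactonisation of this γ,δ-unsaturated acid the carboxylate can reach the iodonium ion of C1=C2 only at C1 and only from its own face (bridged γ-lactone), which fixes both the position and the configuration of the C1 oxygen.

Step 17
Reactants: 26 iodolactone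
Product: 27 bridged C6→C1 γ-lactone of ring A (C2 now CH2)
Conditions: Bu3SnH, AIBN (cat.), benzene, 80 °C
Reagents that add atoms: none
Why: Radical chain dehalogenation removes the secondary iodide without affecting the ethers or the lactone.

Step 18
Reactants: 27 bridged γ-lactone
Product: 28 ring A diol (C6 CH2OH on C5; 1-OH on the face of C20, C6 and C19; C9 OTBS, C20 OBn, C19 OPMB)
Conditions: LiAlH4, THF, 0 °C → rt
Reagents that add atoms: none
Why: Hydride reduction of the lactone gives the primary C6 alcohol and releases the secondary C1 alcohol with its configuration unchanged.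

Step 19
Reactants: 28 ring A diol
Product: 29 6-O-tert-butyldiphenylsilyl ether of 28
Conditions: t-BuPh2SiCl (1.1 equiv), imidazole, DMF, rt
Reagents that add atoms: tert-butylchlorodiphenylsilane, CC(C)(C)[Si](Cl)(c1ccccc1)c1ccccc1
Why: The bulky silyl chloride reacts at the primary C6 hydroxyl and not at the hindered secondary C1 hydroxyl next to C10.

Step 20
Reactants: 29 6-O-silyl ether
Product: 30 1,19-diol (29 without the 4-methoxybenzyl group)
Conditions: DDQ (1.3 equiv), CH2Cl2/pH 7 buffer, 0 °C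
Reagents that add atoms: none
Why: Oxidative cleavage of the electron-rich 4-methoxybenzyl ether by DDQ frees C19 OH and leaves the benzyl and silyl ethers intact.

Step 21
Reactants: 30 1,19-diol; 31 acetic anhydride
Product: 32 1,19-diacetate (C9 OTBS, C20 OBn, C6 OSi-t-BuPh2)
Conditions: 31, DMAP, pyridine, rt → 40 °C
Reagents that add atoms: none
Why: DMAP-catalysed acylation esterifies the primary C19 and the hindered secondary C1 hydroxyl in one operation.

Step 22
Reactants: 32 1,19-diacetate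
Product: 33 C20 alcohol (32 without the benzyl group)
Conditions: H2 (1 atm), Pd/C, EtOAc, rt
Reagents that add atoms: none
Why: Hydrogenolysis of the benzyl ether is done at a stage with no alkene and no sulfur in the molecule, and acetates and silyl ethers are inert to it.

Step 23
Reactants: 34 2,2-dimethyl-1,3-dioxane-4,6-dione; 35 ethanethiol
Product: 36 3-(ethylsulfanyl)-3-oxopropanoic acid
Conditions: MeCN, 80 °C, sealed tube
Reagents that add atoms: none
Why: The thiol opens the cyclic acylal at an acyl carbon (acyl substitution) and acetone is lost, which gives the malonic acid half thioester.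

Step 24
Reactants: 33 C20 alcohol; 36 3-(ethylsulfanyl)-3-oxopropanoic acid
Product: 37 C20 ester of 33 with 36 (O20–CO–CH2–CO–SEt)
Conditions: EDC·HCl, DMAP (0.1 equiv), CH2Cl2, 0 °C → rt
Reagents that add atoms: none
Why: Carbodiimide esterification (Steglich type) acylates the neopentyl C20 alcohol, helped by the easy activation of malonic half acids.

Step 25
Reactants: 37 C20 thiomalonate
Product: 38 C9 alcohol (37 without the tert-butyldimethylsilyl group)
Conditions: HF·pyridine, pyridine, THF, 0 °C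
Reagents that add atoms: none
Why: Buffered HF·pyridine cleaves the tert-butyldimethylsilyl ether much faster than the tert-butyldiphenylsilyl ether, and the acidic medium suppresses acyl migration from O20 to O9.

Step 26
Reactants: 38 C9 alcohol
Product: 40 spiro α,β-unsaturated δ-lactone (C7 lactone carbonyl, C8=C9, S-ethyl thioester C15 on C8; 1,19-diacetate, C6 OSi-t-BuPh2), via aldehyde 39 (not isolated)
Conditions: Dess–Martin periodinane, NaHCO3, CH2Cl2, 0 °C → rt; filtration; then piperidinium acetate (0.2 equiv), 4 Å molecular sieves, benzene, 50 °C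
Reagents that add atoms: none
Why: Dess–Martin oxidation gives the non-enolisable C9 aldehyde, and amine-catalysed intramolecular Knoevenagel condensation with the active methylene of the tethered thiomalonate closes the six-membered unsaturated lactone.

Step 27
Reactants: 40 spiro unsaturated lactone; 41 buta-1,3-diene
Product: 42 cis-fused Diels–Alder adduct (ring C cyclohexene with C12=C13; C8 quaternary with C(=O)SEt cis to H9; C9–C11 bond on the C1 side of the spiro centre)
Conditions: 41 (excess), ZnCl2 (1.5 equiv), CH2Cl2, 0 °C → rt, sealed tube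
Reagents that add atoms: none
Why: In this Lewis-acid-promoted Diels–Alder reaction of a doubly activated dienophile, suprafacial addition keeps C15 cis to H9 at C8, and the diene should approach C9 anti to the more substituted C5 branch of the spiro centre (the C4 methyl is syn to C9), that is from the C1 side, which sets C9.

Step 28
Reactants: 42 Diels–Alder adduct
Product: 43 C15 aldehyde (C8–CHO)
Conditions: Et3SiH (3 equiv), Pd/C (10 mol %), acetone, rt
Reagents that add atoms: none
Why: Fukuyama reduction (silane/palladium hydrogenolysis of the thioester) stops at the aldehyde and leaves the lactone, the acetates and the isolated ring alkene alone.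

Step 29
Reactants: 43 C15 aldehyde; 44 ethynylmagnesium bromide
Product: 45 C15 propargylic alcohols (C8–CH(OH)–C≡CH, both C15 epimers)
Conditions: 44 (1.3 equiv), THF, −78 °C; aq. NH4Cl
Reagents that add atoms: none
Why: At −78 °C the alkynyl Grignard reagent adds to the aldehyde far faster than to the lactone or the acetates (1,2-addition), and the new C15 centre need not be controlled.

Step 30
Reactants: 45 C15 propargylic alcohols
Product: 47 15-hydroxy-16-ene with the complete bicyclo[3.2.1]octane (rings C and D; C6 OSi-t-BuPh2), via vinylstannane 46 (not isolated)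
Conditions: Bu3SnH (1.5 equiv, 0.1 M), AIBN (cat.), benzene, 80 °C; concentrate; then TsOH·H2O, CH2Cl2, 0 °C
Reagents that add atoms: none
Why: Tin-radical addition to the terminal alkyne gives a C16 vinyl radical that cyclises 5-exo onto C13 of the ring alkene, where only one bridgehead geometry is possible, and acid protodestannylation then leaves the exocyclic methylene (hydrostannylative vinyl-radical cyclisation).

Step 31
Reactants: 47 15-hydroxy-16-ene
Product: 48 6-O-tert-butyldiphenylsilyl ether of the target (15-oxo-16-ene)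
Conditions: Dess–Martin periodinane, NaHCO3, CH2Cl2, rt
Reagents that add atoms: none
Why: Dess–Martin oxidation converts both epimers of the allylic C15 alcohol into the α-methylene ketone.

Step 32
Reactants: 48 6-O-silyl ether of the target
Product: 49 CNP0105570.2 (1,19-diacetoxy-6-hydroxy-15-oxo-6,7-seco-ent-kaur-16-en-7,20-olide, 1-OAc cis to C20)
Conditions: HF·pyridine, pyridine, THF, 0 °C → rt
Reagents that add atoms: none
Why: Buffered fluoride cleavage of the silyl ether frees C6 OH under conditions mild enough to avoid acetate migration and conjugate addition to the enone.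

**Compound list**

1 | (S)-but-3-yn-2-ol | C[C@H](O)C#C | starting material
2 | oxirane | C1CO1 | starting material
3 | (5S)-hex-3-yne-1,5-diol | C[C@H](O)C#CCCO | intermediate
4 | (2S)-6-[(triethylsilyl)oxy]hex-3-yn-2-ol | C[C@H](O)C#CCCO[Si](CC)(CC)CC | intermediate
5 | (2S,3Z)-4-iodo-6-[(triethylsilyl)oxy]hex-3-en-2-ol | C[C@H](O)/C=C(\I)CCO[Si](CC)(CC)CC | intermediate
6 | (2S,3E)-4-methyl-6-[(triethylsilyl)oxy]hex-3-en-2-ol | C[C@H](O)/C=C(\C)CCO[Si](CC)(CC)CC | intermediate
7 | 1,1-dimethoxy-N,N-dimethylethanamine | COC(C)(OC)N(C)C | starting material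
8 | ketene N,O-acetal: N,N-dimethyl-1-{[(2S,3E)-4-methyl-6-[(triethylsilyl)oxy]hex-3-en-2-yl]oxy}ethenamine | C=C(N(C)C)O[C@@H](C)/C=C(\C)CCO[Si](CC)(CC)CC | intermediate
9 | (3S,4E)-N,N,3-trimethyl-3-{2-[(triethylsilyl)oxy]ethyl}hex-4-enamide | C/C=C/[C@@](C)(CCO[Si](CC)(CC)CC)CC(=O)N(C)C | intermediate
10 | (3S)-N,N,3-trimethyl-4-oxo-3-{2-[(triethylsilyl)oxy]ethyl}butanamide | O=C[C@@](C)(CCO[Si](CC)(CC)CC)CC(=O)N(C)C | intermediate
11 | (3S)-4-hydroxy-N,N,3-trimethyl-3-{2-[(triethylsilyl)oxy]ethyl}butanamide | OC[C@@](C)(CCO[Si](CC)(CC)CC)CC(=O)N(C)C | intermediate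
12 | (3S)-4-[(4-methoxybenzyl)oxy]-N,N,3-trimethyl-3-{2-[(triethylsilyl)oxy]ethyl}butanamide | COc1ccc(COC[C@@](C)(CCO[Si](CC)(CC)CC)CC(=O)N(C)C)cc1 | intermediate
13 | benzyl prop-2-yn-1-yl ether | C#CCOCc1ccccc1 | starting material
14 | (6S)-1-(benzyloxy)-7-[(4-methoxybenzyl)oxy]-6-methyl-6-{2-[(triethylsilyl)oxy]ethyl}hept-2-yn-4-one | COc1ccc(COC[C@@](C)(CCO[Si](CC)(CC)CC)CC(=O)C#CCOCc2ccccc2)cc1 | intermediate
15 | (4S,6S)-1-(benzyloxy)-7-[(4-methoxybenzyl)oxy]-6-methyl-6-{2-[(triethylsilyl)oxy]ethyl}hept-2-yn-4-ol | COc1ccc(COC[C@@](C)(CCO[Si](CC)(CC)CC)C[C@H](O)C#CCOCc2ccccc2)cc1 | intermediate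
16 | (2Z,4S,6S)-1-(benzyloxy)-2-iodo-7-[(4-methoxybenzyl)oxy]-6-methyl-6-{2-[(triethylsilyl)oxy]ethyl}hept-2-en-4-ol | COc1ccc(COC[C@@](C)(CCO[Si](CC)(CC)CC)C[C@H](O)/C=C(\I)COCc2ccccc2)cc1 | intermediate
17 | (tributylstannyl)methanol | CCCC[Sn](CCCC)(CCCC)CO | starting material
18 | (2E,4S,6S)-2-[(benzyloxy)methyl]-7-[(4-methoxybenzyl)oxy]-6-methyl-6-{2-[(triethylsilyl)oxy]ethyl}hept-2-ene-1,4-diol | COc1ccc(COC[C@@](C)(CCO[Si](CC)(CC)CC)C[C@H](O)/C=C(\CO)COCc2ccccc2)cc1 | intermediate
19 | (2Z,4S,6S)-1-(benzyloxy)-2-({[tert-butyl(dimethyl)silyl]oxy}methyl)-7-[(4-methoxybenzyl)oxy]-6-methyl-6-{2-[(triethylsilyl)oxy]ethyl}hept-2-en-4-ol | COc1ccc(COC[C@@](C)(CCO[Si](CC)(CC)CC)C[C@H](O)/C=C(\CO[Si](C)(C)C(C)(C)C)COCc2ccccc2)cc1 | intermediate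
20 | (3S,5S,6Z)-8-(benzyloxy)-7-({[tert-butyl(dimethyl)silyl]oxy}methyl)-3-{[(4-methoxybenzyl)oxy]methyl}-3-methyloct-6-ene-1,5-diol | COc1ccc(COC[C@@](C)(CCO)C[C@H](O)/C=C(\CO[Si](C)(C)C(C)(C)C)COCc2ccccc2)cc1 | intermediate
21 | lactol: (4R,6S)-6-[(1Z)-3-(benzyloxy)-2-({[tert-butyl(dimethyl)silyl]oxy}methyl)prop-1-en-1-yl]-4-{[(4-methoxybenzyl)oxy]methyl}-4-methyloxan-2-ol (both anomers) | OC1C[C@](C)(COCc2ccc(OC)cc2)C[C@@H](/C=C(/COCc2ccccc2)\CO[Si](C)(C)C(C)(C)C)O1 | intermediate
22 | (4R,6S)-6-[(1Z)-3-(benzyloxy)-2-({[tert-butyl(dimethyl)silyl]oxy}methyl)prop-1-en-1-yl]-4-{[(4-methoxybenzyl)oxy]methyl}-4-methyloxan-2-one | O=C1C[C@](C)(COCc2ccc(OC)cc2)C[C@@H](/C=C(/COCc2ccccc2)\CO[Si](C)(C)C(C)(C)C)O1 | intermediate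
23 | silyl ketene acetal: (2S,4R)-2-[(1Z)-3-(benzyloxy)-2-({[tert-butyl(dimethyl)silyl]oxy}methyl)prop-1-en-1-yl]-4-{[(4-methoxybenzyl)oxy]methyl}-4-methyl-6-[(trimethylsilyl)oxy]-3,4-dihydro-2H-pyran | C[Si](C)(C)OC1=C[C@](C)(COCc2ccc(OC)cc2)C[C@@H](/C=C(/COCc2ccccc2)\CO[Si](C)(C)C(C)(C)C)O1 | intermediate
24 | trimethylsilyl ester of acid 25 | CC(C)(C)[Si](C)(C)OC[C@]1(COCc2ccccc2)C=CC[C@@](C)(COCc2ccc(OC)cc2)[C@H]1C(=O)O[Si](C)(C)C | intermediate
25 | (1R,2R,6R)-2-[(benzyloxy)methyl]-2-({[tert-butyl(dimethyl)silyl]oxy}methyl)-6-{[(4-methoxybenzyl)oxy]methyl}-6-methylcyclohex-3-ene-1-carboxylic acid | CC(C)(C)[Si](C)(C)OC[C@]1(COCc2ccccc2)C=CC[C@@](C)(COCc2ccc(OC)cc2)[C@H]1C(=O)O | intermediate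
26 | ring A iodolactone (C6(=O)–O–C1 bridge, 2-iodo trans to the lactone oxygen) | CC(C)(C)[Si](C)(C)OC[C@]1(COCc2ccccc2)[C@@H]3[C@H](I)C[C@@](C)(COCc2ccc(OC)cc2)[C@H]1C(=O)O3 | intermediate
27 | ring A bridged γ-lactone (C6(=O)–O–C1, C2 H2) | CC(C)(C)[Si](C)(C)OC[C@]1(COCc2ccccc2)[C@@H]3CC[C@@](C)(COCc2ccc(OC)cc2)[C@H]1C(=O)O3 | intermediate
28 | ring A diol (C6 OH, 1-OH; C9 OTBS, C20 OBn, C19 OPMB) | CC(C)(C)[Si](C)(C)OC[C@]1(COCc2ccccc2)[C@@H](O)CC[C@@](C)(COCc2ccc(OC)cc2)[C@H]1CO | intermediate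
29 | 6-O-tert-butyldiphenylsilyl ether of 28 | CC(C)(C)[Si](C)(C)OC[C@]1(COCc2ccccc2)[C@@H](O)CC[C@@](C)(COCc2ccc(OC)cc2)[C@H]1CO[Si](c2ccccc2)(c2ccccc2)C(C)(C)C | intermediate
30 | 1,19-diol (C9 OTBS, C20 OBn, C6 OSi-t-BuPh2) | CC(C)(C)[Si](C)(C)OC[C@]1(COCc2ccccc2)[C@@H](O)CC[C@@](C)(CO)[C@H]1CO[Si](c2ccccc2)(c2ccccc2)C(C)(C)C | intermediate
31 | acetic anhydride | CC(=O)OC(C)=O | starting material
32 | 1,19-diacetate (C9 OTBS, C20 OBn, C6 OSi-t-BuPh2) | CC(C)(C)[Si](C)(C)OC[C@]1(COCc2ccccc2)[C@@H](OC(C)=O)CC[C@@](C)(COC(C)=O)[C@H]1CO[Si](c2ccccc2)(c2ccccc2)C(C)(C)C | intermediate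
33 | C20 alcohol (1,19-diacetate, C9 OTBS, C6 OSi-t-BuPh2) | CC(C)(C)[Si](C)(C)OC[C@]1(CO)[C@@H](OC(C)=O)CC[C@@](C)(COC(C)=O)[C@H]1CO[Si](c2ccccc2)(c2ccccc2)C(C)(C)C | intermediate
34 | 2,2-dimethyl-1,3-dioxane-4,6-dione | CC1(C)OC(=O)CC(=O)O1 | starting material
35 | ethanethiol | CCS | starting material
36 | 3-(ethylsulfanyl)-3-oxopropanoic acid | CCSC(=O)CC(=O)O | intermediate
37 | C20 O-[3-(ethylsulfanyl)-3-oxopropanoyl] ester of 33 | CC(C)(C)[Si](C)(C)OC[C@]1(COC(=O)CC(=O)SCC)[C@@H](OC(C)=O)CC[C@@](C)(COC(C)=O)[C@H]1CO[Si](c2ccccc2)(c2ccccc2)C(C)(C)C | intermediate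
38 | C9 alcohol (37 without TBS) | OC[C@]1(COC(=O)CC(=O)SCC)[C@@H](OC(C)=O)CC[C@@](C)(COC(C)=O)[C@H]1CO[Si](c2ccccc2)(c2ccccc2)C(C)(C)C | intermediate
39 | C9 aldehyde | O=C[C@]1(COC(=O)CC(=O)SCC)[C@@H](OC(C)=O)CC[C@@](C)(COC(C)=O)[C@H]1CO[Si](c2ccccc2)(c2ccccc2)C(C)(C)C | intermediate
40 | spiro α,β-unsaturated δ-lactone with C8 S-ethyl thioester (C8=C9) | CCSC(=O)C1=C[C@]2(COC1=O)[C@@H](OC(C)=O)CC[C@@](C)(COC(C)=O)[C@H]2CO[Si](c1ccccc1)(c1ccccc1)C(C)(C)C | intermediate
41 | buta-1,3-diene | C=CC=C | starting material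
42 | Diels–Alder adduct (ring C, C12=C13; C8 thioester cis to H9) | CCSC(=O)[C@]23CC=CC[C@H]2[C@]1(COC3=O)[C@@H](OC(C)=O)CC[C@@](C)(COC(C)=O)[C@H]1CO[Si](c1ccccc1)(c1ccccc1)C(C)(C)C | intermediate
43 | C15 aldehyde | O=C[C@]23CC=CC[C@H]2[C@]1(COC3=O)[C@@H](OC(C)=O)CC[C@@](C)(COC(C)=O)[C@H]1CO[Si](c1ccccc1)(c1ccccc1)C(C)(C)C | intermediate
44 | ethynylmagnesium bromide | C#C[Mg]Br | starting material
45 | C15 propargylic alcohols (both C15 epimers) | C#CC(O)[C@]23CC=CC[C@H]2[C@]1(COC3=O)[C@@H](OC(C)=O)CC[C@@](C)(COC(C)=O)[C@H]1CO[Si](c1ccccc1)(c1ccccc1)C(C)(C)C | intermediate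
46 | bicyclo[3.2.1]octane vinylstannane (C16=C17H–SnBu3, both alkene isomers, both C15 epimers) | CCCC[Sn](CCCC)(CCCC)C=C1C(O)[C@]23C[C@H]1CC[C@H]2[C@]1(COC3=O)[C@@H](OC(C)=O)CC[C@@](C)(COC(C)=O)[C@H]1CO[Si](c1ccccc1)(c1ccccc1)C(C)(C)C | intermediate
47 | 15-hydroxy-16-ene (both C15 epimers; C6 OSi-t-BuPh2) | C=C1C(O)[C@]23C[C@H]1CC[C@H]2[C@]1(COC3=O)[C@@H](OC(C)=O)CC[C@@](C)(COC(C)=O)[C@H]1CO[Si](c1ccccc1)(c1ccccc1)C(C)(C)C | intermediate
48 | 6-O-tert-butyldiphenylsilyl ether of the target | C=C1C(=O)[C@]23C[C@H]1CC[C@H]2[C@]1(COC3=O)[C@@H](OC(C)=O)CC[C@@](C)(COC(C)=O)[C@H]1CO[Si](c1ccccc1)(c1ccccc1)C(C)(C)C | intermediate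
49 | CNP0105570.2 | C=C1C(=O)[C@]23C[C@H]1CC[C@H]2[C@]1(COC3=O)[C@@H](OC(C)=O)CC[C@@](C)(COC(C)=O)[C@H]1CO | target

**Step count and risks**

Total steps: 32. Longest linear sequence: 31 steps (steps 1–22 and 24–32); step 23 is a one-step branch that makes acid 36.

Steps most likely to fail:

1. Step 15. Enolisation may be incomplete, the labile silyl ketene acetal may hydrolyse back to the lactone, or the shift may be slow because two adjacent congested centres form beside quaternary C4. The fallback makes the same C5–C10 bond from a neutral enol ether. Lactone 22 would be reduced with i-Bu2AlH at −78 °C to lactol 21, which would be dehydrated (MsCl, Et3N, then warming) to the 2-alkenyl-3,4-dihydro-2H-pyran F1. Heating F1 in a sealed tube at about 200 °C should bring about the aliphatic Claisen ring contraction through the same boat to the cyclohexenecarbaldehyde F2. Pinnick oxidation (NaClO2, NaH2PO4, 2-methylbut-2-ene) of F2 would return to the route at acid 25.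

2. Step 27. Conversion may be low because the dienophile carbon C9 sits next to the spiro centre and butadiene is a weak diene, and some diene may add from the C5 face. The fallback sets out from 40 with the far more reactive 2-(trimethylsilyloxy)buta-1,3-diene, whose oxygen-bearing carbon should end para to C8, giving the C12 trimethylsilyl enol ether F3. Treatment with CsF and PhNTf2 would convert it into the C12 enol triflate F4, and reduction with Pd(OAc)2, PPh3, HCO2H and Bu3N would remove the triflate and return to the route at 42.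

3. Step 30. The cyclised radical may rearrange to the bicyclo[2.2.2]octane skeleton (homoallyl–homoallyl rearrangement), or the vinyl radical may take up hydrogen before it cyclises. The fallback is a non-radical, palladium-hydride reductive enyne cyclisation that sets out from 45: Pd2(dba)3·CHCl3, P(o-tolyl)3, AcOH and Et3SiH in toluene. Hydropalladation of the alkyne, 5-exo carbopalladation of C12=C13 and silane cleavage of the C12–Pd bond would give 47 directly, so no new compound arises.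

Further compounds
F1 | step 15 | (2S,4R)-2-[(1Z)-3-(benzyloxy)-2-({[tert-butyl(dimethyl)silyl]oxy}methyl)prop-1-en-1-yl]-4-{[(4-methoxybenzyl)oxy]methyl}-4-methyl-3,4-dihydro-2H-pyran | O1C=C[C@](C)(COCc2ccc(OC)cc2)C[C@H]1/C=C(/COCc2ccccc2)\CO[Si](C)(C)C(C)(C)C
F2 | step 15 | (1R,2R,6R)-2-[(benzyloxy)methyl]-2-({[tert-butyl(dimethyl)silyl]oxy}methyl)-6-{[(4-methoxybenzyl)oxy]methyl}-6-methylcyclohex-3-ene-1-carbaldehyde | CC(C)(C)[Si](C)(C)OC[C@]1(COCc2ccccc2)C=CC[C@@](C)(COCc2ccc(OC)cc2)[C@H]1C=O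
F3 | step 27 | C12 trimethylsilyl enol ether analogue of 42 (C12(OSiMe3)=C13) | CCSC(=O)[C@]23CC=C(O[Si](C)(C)C)C[C@H]2[C@]1(COC3=O)[C@@H](OC(C)=O)CC[C@@](C)(COC(C)=O)[C@H]1CO[Si](c1ccccc1)(c1ccccc1)C(C)(C)C
F4 | step 27 | C12 enol trifluoromethanesulfonate analogue of 42 | CCSC(=O)[C@]23CC=C(OS(=O)(=O)C(F)(F)F)C[C@H]2[C@]1(COC3=O)[C@@H](OC(C)=O)CC[C@@](C)(COC(C)=O)[C@H]1CO[Si](c1ccccc1)(c1ccccc1)C(C)(C)C
F0 | step 30 | none | none
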